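**Retrosynthetic overview**
1. Target ⇐ hydroxy enol lactone 20 (lactone → lactol → C2 acetate, C13 acetate); the cycloheptane, the last ring, ⇐ C1–C10 samarium Reformatsky closure of chloro lactone 19 onto the methyl ketone.
2. Dihydropyranone ⇐ oxa-Diels–Alder (C2–O and C1–C5 bonds) of enal 15 with chloro ketene acetal 17.
3. Oxepene ⇐ C15–O bond: oxa-Michael/Horner–Wadsworth–Emmons annulation of lactol 8 with phosphonoacrylate 9 (the central step).
4. Lactol 8 ⇐ trans-cyclopropane 5 ⇐ organocatalytic Michael-initiated ring closure of (2E)-hepta-2,6-dienal 3 with diethyl bromomalonate 4.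
5. Ring order: cyclopropane → temporary oxolane lactol → oxepene → dihydropyranone → cycloheptane.

Assumption: the SMILES is read literally; it places C5 and C8 on opposite faces of the cyclopropane (a trans-fused bicyclo[5.1.0]octane), and the route is built to deliver exactly that relative and absolute configuration.
Locants (2,3-secoaromadendrane numbering): C1 and C5 ring-fusion CH; C2 acetal CH; C3=C4 enol ether; C6, C7, C11 cyclopropane; C8, C9 CH2CH2; C10 carbinol; C12 ring OCH2 on C11; C13 CH2OAc; C14 CH3; C15 ring OCH2 on C4.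

Step 1
Reactants: 1 hexa-1,5-diene; 2 (E)-but-2-enal
Product: 3 (2E)-hepta-2,6-dienal
Conditions: second-generation Grubbs catalyst (2 mol%), 1 (5 equiv), CH2Cl2, 40 °C
Reagents that add atoms: none
Why: Olefin cross-metathesis of a terminal alkene with crotonaldehyde gives the E-enal reliably, the excess of the cheap diene suppresses double metathesis, and no stereocentre is formed.

Step 2
Reactants: 3 (2E)-hepta-2,6-dienal; 4 diethyl 2-bromopropanedioate
Product: 5 diethyl (2R,3R)-2-(but-3-en-1-yl)-3-formylcyclopropane-1,1-dicarboxylate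
Conditions: (S)-α,α-diphenylprolinol trimethylsilyl ether (20 mol%), 2,6-lutidine (1.1 equiv), CH2Cl2, 0 °C to rt
Reagents that add atoms: none
Why: Organocatalytic Michael-initiated ring closure (iminium then enamine catalysis): the (S)-catalyst shields one face of the E-iminium, the bromomalonate adds to C7 on the open face and the enamine displaces bromide, giving the trans (2R,3R) cyclopropane that fixes C6 and C7 with their carbon substituents on opposite faces.

Step 3
Reactants: 5 diethyl (2R,3R)-2-(but-3-en-1-yl)-3-formylcyclopropane-1,1-dicarboxylate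
Product: 6 diethyl (2R,3R)-2-(but-3-en-1-yl)-3-(dimethoxymethyl)cyclopropane-1,1-dicarboxylate
Conditions: HC(OMe)3, MeOH, pyridinium p-toluenesulfonate (cat.), rt
Reagents that add atoms: trimethyl orthoformate, COC(OC)OC; methanol, CO
Why: Acid-catalysed acetalisation masks the aldehyde so that only the two esters are reduced in the next step; no stereocentre is touched.

Step 4
Reactants: 6 diethyl (2R,3R)-2-(but-3-en-1-yl)-3-(dimethoxymethyl)cyclopropane-1,1-dicarboxylate
Product: 8 6-(but-3-en-1-yl)-5-(hydroxymethyl)-3-oxabicyclo[3.1.0]hexan-2-ol, via diol acetal 7 (not isolated)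
Conditions: LiAlH4, THF, 0 °C; then aq. oxalic acid, THF, rt
Reagents that add atoms: water, O
Why: LiAlH4 ester reduction followed by acetal hydrolysis; only the hydroxymethyl group cis to the formyl group can reach it, so lactol formation tells the two CH2OH groups apart and makes C11 a defined stereocentre.

Step 5
Reactants: 8 6-(but-3-en-1-yl)-5-(hydroxymethyl)-3-oxabicyclo[3.1.0]hexan-2-ol; 9 ethyl 2-(diethoxyphosphoryl)prop-2-enoate
Product: 11 ethyl 8-(but-3-en-1-yl)-1-(hydroxymethyl)-3-oxabicyclo[5.1.0]oct-5-ene-5-carboxylate, via phosphonate aldehyde 10 (not isolated)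
Conditions: Cs2CO3 (1.5 equiv), 9 (1.3 equiv), THF, 0 to 45 °C
Reagents that add atoms: none
Why: Proposed new method: an oxa-Michael/Horner–Wadsworth–Emmons [4+3] annulation in which a γ-lactol acts as a latent oxido-aldehyde — Cs2CO3 opens the lactolate, the alkoxide adds to the phosphonoacrylate to form the C15–O bond, and the phosphonate carbanion so formed olefinates the unmasked aldehyde through a seven-membered transition state (C4=C5), while the adduct of the other hydroxyl cannot cyclise and reverts; the closest known reaction type is the tandem oxa-Michael/HWE annulation of salicylaldehydes and α-hydroxy ketones with 2-phosphonoacrylates to 2H-chromenes and 2,5-dihydrofurans.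

Step 6
Reactants: 11 ethyl 8-(but-3-en-1-yl)-1-(hydroxymethyl)-3-oxabicyclo[5.1.0]oct-5-ene-5-carboxylate
Product: 12 [8-(but-3-en-1-yl)-3-oxabicyclo[5.1.0]oct-5-ene-1,5-diyl]dimethanol
Conditions: i-Bu2AlH (4 equiv), CH2Cl2, −78 to −40 °C; aq. KNaC4H4O6 work-up
Reagents that add atoms: none
Why: 1,2-Reduction of the unsaturated ester with i-Bu2AlH gives the allylic alcohol without touching the alkenes or the cyclopropane.

Step 7
Reactants: 12 [8-(but-3-en-1-yl)-3-oxabicyclo[5.1.0]oct-5-ene-1,5-diyl]dimethanol
Product: 13 8-(but-3-en-1-yl)-1-(hydroxymethyl)-3-oxabicyclo[5.1.0]oct-5-ene-5-carbaldehyde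
Conditions: MnO2 (15 equiv), CH2Cl2, rt
Reagents that add atoms: none
Why: MnO2 oxidation is selective for the allylic alcohol, so the saturated C13 hydroxyl is left alone and the enal (future 1-oxadiene) is obtained.

Step 8
Reactants: 13 8-(but-3-en-1-yl)-1-(hydroxymethyl)-3-oxabicyclo[5.1.0]oct-5-ene-5-carbaldehyde
Product: 14 [8-(but-3-en-1-yl)-5-formyl-3-oxabicyclo[5.1.0]oct-5-en-1-yl]methyl acetate
Conditions: Ac2O, pyridine, DMAP (cat.), CH2Cl2, 0 °C
Reagents that add atoms: acetic anhydride, CC(=O)OC(C)=O
Why: O-Acetylation caps the only free hydroxyl, which would otherwise add to the ketene acetal in step 11 and protonate the samarium enolate in step 12.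

Step 9
Reactants: 14 [8-(but-3-en-1-yl)-5-formyl-3-oxabicyclo[5.1.0]oct-5-en-1-yl]methyl acetate
Product: 15 [5-formyl-8-(3-oxobutyl)-3-oxabicyclo[5.1.0]oct-5-en-1-yl]methyl acetate
Conditions: PdCl2 (10 mol%), 1,4-benzoquinone (1.2 equiv), DMF/H2O (7:1), rt
Reagents that add atoms: water, O
Why: Tsuji–Wacker oxidation turns the terminal alkene into the methyl ketone (C10 and C14) with Markovnikov selectivity, the conjugated trisubstituted ring alkene being inert.

Step 10
Reactants: 16 1,1-dichloro-2,2-diethoxyethane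
Product: 17 2-chloro-1,1-diethoxyethene
Conditions: KOt-Bu, THF, 0 °C to rt; distillation
Reagents that add atoms: none
Why: Base-induced dehydrochlorination (E2 elimination) of a dichloroacetal is the standard way to a halo ketene acetal.

Step 11
Reactants: 15 [5-formyl-8-(3-oxobutyl)-3-oxabicyclo[5.1.0]oct-5-en-1-yl]methyl acetate; 17 2-chloro-1,1-diethoxyethene
Product: 19 tricyclic 1-chloro enol lactone, via tricyclic ortho ester 18 (not isolated)
Conditions: 17 (2.5 equiv), toluene, 90 °C; then Me3SiBr (1.2 equiv), 2,6-lutidine (0.2 equiv), CH2Cl2, −20 °C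
Reagents that add atoms: none
Why: Inverse-electron-demand oxa-Diels–Alder reaction of the enal (1-oxadiene) with the electron-rich ketene acetal forms the C2–O and C1–C5 bonds, the dienophile adding to C5 on the face anti to the cyclopropane CH (C7), whose endo hydrogen covers the other face, which sets C5; Me3SiBr then dealkylates the ortho ester to the enol lactone (C1 is a mixture that is erased in step 12).

Step 12
Reactants: 19 tricyclic 1-chloro enol lactone
Product: 20 tetracyclic hydroxy enol lactone
Conditions: SmI2 (2.5 equiv), THF/HMPA (10:1), −78 °C; aq. NH4Cl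
Reagents that add atoms: none
Why: Samarium diiodide-mediated intramolecular Reformatsky reaction: reduction of the C–Cl bond gives a samarium enolate that adds irreversibly to the tethered methyl ketone, the tether from C7 reaching only the enolate face syn to C6 (H1 and H5 cis) and the samarium chelate between enolate and ketone oxygens placing the new hydroxyl cis to C2, which sets C1 and C10 and closes the strained trans-fused cycloheptane.

Step 13
Reactants: 20 tetracyclic hydroxy enol lactone
Product: 22 target CNP0250836.2, via lactol triol 21 (not isolated)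
Conditions: i-Bu2AlH (5 equiv), CH2Cl2, −78 °C; aq. KNaC4H4O6; then Ac2O, Et3N, DMAP (cat.), CH2Cl2, 0 °C
Reagents that add atoms: acetic anhydride, CC(=O)OC(C)=O
Why: Lactone-to-lactol reduction with i-Bu2AlH (which also removes the temporary acetate) followed by O-acylation: the mutarotating lactol is acetylated to the axial anomeric acetate trans to the C1–C10 bond (anomeric effect), the primary C13 hydroxyl is acetylated as well, and the tertiary C10 hydroxyl is too hindered to react at 0 °C.

**Compound list**
1 | hexa-1,5-diene | C=CCCC=C | starting material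
2 | (E)-but-2-enal (crotonaldehyde) | C/C=C/C=O | starting material
3 | (2E)-hepta-2,6-dienal | O=C/C=C/CCC=C | intermediate
4 | diethyl 2-bromopropanedioate (diethyl bromomalonate) | CCOC(=O)C(Br)C(=O)OCC | starting material
5 | diethyl (2R,3R)-2-(but-3-en-1-yl)-3-formylcyclopropane-1,1-dicarboxylate (butenyl and formyl trans) | O=C[C@@H]1[C@@H](CCC=C)C1(C(=O)OCC)C(=O)OCC | intermediate
6 | diethyl (2R,3R)-2-(but-3-en-1-yl)-3-(dimethoxymethyl)cyclopropane-1,1-dicarboxylate | COC(OC)[C@@H]1[C@@H](CCC=C)C1(C(=O)OCC)C(=O)OCC | intermediate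
7 | diol acetal: [(2R,3R)-2-(but-3-en-1-yl)-3-(dimethoxymethyl)cyclopropane-1,1-diyl]dimethanol | COC(OC)[C@@H]1[C@@H](CCC=C)C1(CO)CO | intermediate
8 | 6-(but-3-en-1-yl)-5-(hydroxymethyl)-3-oxabicyclo[3.1.0]hexan-2-ol (lactol, anomeric mixture; ring O–CH2 on the hydroxymethyl-bearing bridgehead, butenyl exo) | OC[C@@]12COC(O)[C@@H]1[C@H]2CCC=C | intermediate
9 | ethyl 2-(diethoxyphosphoryl)prop-2-enoate | C=C(C(=O)OCC)P(=O)(OCC)OCC | starting material
10 | phosphonate aldehyde: ethyl 3-{[2-(but-3-en-1-yl)-3-formyl-1-(hydroxymethyl)cyclopropyl]methoxy}-2-(diethoxyphosphoryl)propanoate (ether on the CH2 cis to formyl) | OC[C@@]1(COCC(C(=O)OCC)P(=O)(OCC)OCC)[C@H](C=O)[C@H]1CCC=C | intermediate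
11 | ethyl 8-(but-3-en-1-yl)-1-(hydroxymethyl)-3-oxabicyclo[5.1.0]oct-5-ene-5-carboxylate (cis-fused, butenyl exo) | OC[C@@]12COCC(C(=O)OCC)=C[C@@H]1[C@H]2CCC=C | intermediate
12 | [8-(but-3-en-1-yl)-3-oxabicyclo[5.1.0]oct-5-ene-1,5-diyl]dimethanol | OC[C@@]12COCC(CO)=C[C@@H]1[C@H]2CCC=C | intermediate
13 | 8-(but-3-en-1-yl)-1-(hydroxymethyl)-3-oxabicyclo[5.1.0]oct-5-ene-5-carbaldehyde | OC[C@@]12COCC(C=O)=C[C@@H]1[C@H]2CCC=C | intermediate
14 | [8-(but-3-en-1-yl)-5-formyl-3-oxabicyclo[5.1.0]oct-5-en-1-yl]methyl acetate | CC(=O)OC[C@@]12COCC(C=O)=C[C@@H]1[C@H]2CCC=C | intermediate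
15 | [5-formyl-8-(3-oxobutyl)-3-oxabicyclo[5.1.0]oct-5-en-1-yl]methyl acetate | CC(=O)OC[C@@]12COCC(C=O)=C[C@@H]1[C@H]2CCC(C)=O | intermediate
16 | 1,1-dichloro-2,2-diethoxyethane | CCOC(OCC)C(Cl)Cl | starting material
17 | 2-chloro-1,1-diethoxyethene (chloro ketene diethyl acetal) | CCOC(OCC)=CCl | intermediate
18 | tricyclic ortho ester: 3-chloro-2,2-diethoxy-3,4-dihydro-2H-pyran fused through C4–C5 to the oxepane; C13 acetate; 3-oxobutyl on C7; new bond at C5 anti to C7; C1 epimers | CC(=O)OC[C@@]12COCC3=COC(OCC)(OCC)C(Cl)[C@H]3[C@@H]1[C@H]2CCC(C)=O | intermediate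
19 | tricyclic 1-chloro enol lactone: as 18 with C2 as lactone C=O | CC(=O)OC[C@@]12COCC3=COC(=O)C(Cl)[C@H]3[C@@H]1[C@H]2CCC(C)=O | intermediate
20 | tetracyclic hydroxy enol lactone: target skeleton with C2 as lactone C=O, free 10-OH, C13 acetate; H1 and H5 cis, 10-OH cis to C2 | CC(=O)OC[C@@]12COCC3=COC(=O)[C@@H]4[C@H]3[C@@H]1[C@H]2CC[C@]4(C)O | intermediate
21 | lactol triol: 20 with C2 as hemiacetal CH(OH) (anomers) and C13 OH free | OC[C@@]12COCC3=COC(O)[C@@H]4[C@H]3[C@@H]1[C@H]2CC[C@]4(C)O | intermediate
22 | CNP0250836.2: C2 and C13 diacetate, 10-OH, tetracyclic 2,3-secoaromadendrane with a 12,15-ether bridge | CC(=O)OC[C@@]12COCC3=CO[C@H](OC(C)=O)[C@@H]4[C@H]3[C@@H]1[C@H]2CC[C@]4(C)O | target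

**Step count and risks**
Total steps: 13. Longest linear sequence: 12 (steps 1–9 and 11–13; step 10 prepares reagent 17).

Steps most likely to fail:

Step 5 (the proposed annulation). The lactolate may be alkylated at the anomeric oxygen, or the seven-membered olefination may be slow. Fallback with known chemistry, setting out from 8 and coming back at 11: silylation of the primary alcohol (t-BuMe2SiCl, imidazole, CH2Cl2, −20 °C) gives the silyl lactol F1. Wittig methylenation (Ph3P=CH2 from Ph3PCH3Br and KN(SiMe3)2, THF) opens it to the vinylcyclopropane alcohol F2, in which only the hydroxymethyl cis to the vinyl group is free. Williamson etherification with ethyl 2-(bromomethyl)acrylate (NaH, THF, 0 °C) gives the acrylate ether F3. Ring-closing metathesis (second-generation Grubbs catalyst, toluene, 80 °C) closes the oxepene as the silyl ether ester F4, and Bu4NF in THF returns 11.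

Step 11 (oxa-Diels–Alder). The chloro ketene acetal is a weaker dienophile than the parent, the ortho ester may open to an oxo ester instead of the lactone, and face selectivity at C5 rests on substrate control. Fallback setting out from 15 and coming back at 19: Mukaiyama–Michael addition of the known silyl ketene acetal tert-butyl[(2-chloro-1-methoxyethenyl)oxy]dimethylsilane to the enal (LiClO4, Et2O, rt; aqueous HF work-up) gives the open-chain chloro oxo ester F5. Acid-catalysed enol lactonisation (p-TsOH, toluene, reflux, removal of methanol) then closes 19. This replaces the concerted cycloaddition by a Lewis-acid-activated conjugate addition and a separate ring closure.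

Step 12 (samarium Reformatsky closure of the trans-fused seven-membered ring). Strain may let enolate protonation or ketene loss win. Fallback setting out from 15 and coming back at 20: oxa-Diels–Alder reaction with commercial 1,1-diethoxyethene (toluene, 80 °C) gives the chlorine-free ortho ester F6. Me3SiOSO2CF3/Et3N (CH2Cl2, −78 °C) converts it into the cyclic ketene acetal F7, which under catalytic Me3SiOSO2CF3 undergoes an intramolecular Mukaiyama aldol addition to the methyl ketone to give the silyl ether lactone F8. HF·pyridine in THF releases 20. This swaps the reductive samarium enolate for a halogen-free Lewis-acid aldol.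

**Further compounds**
F1 | step 5 | silyl lactol: 6-(but-3-en-1-yl)-5-{[tert-butyl(dimethyl)silyl]oxymethyl}-3-oxabicyclo[3.1.0]hexan-2-ol | CC(C)(C)[Si](C)(C)OC[C@@]12COC(O)[C@@H]1[C@H]2CCC=C
F2 | step 5 | vinylcyclopropane alcohol: [2-(but-3-en-1-yl)-1-{[tert-butyl(dimethyl)silyl]oxymethyl}-3-ethenylcyclopropyl]methanol (CH2OH cis to vinyl) | CC(C)(C)[Si](C)(C)OC[C@@]1(CO)[C@H](C=C)[C@H]1CCC=C
F3 | step 5 | acrylate ether: ethyl 2-({[2-(but-3-en-1-yl)-1-{[tert-butyl(dimethyl)silyl]oxymethyl}-3-ethenylcyclopropyl]methoxy}methyl)prop-2-enoate | CC(C)(C)[Si](C)(C)OC[C@@]1(COCC(=C)C(=O)OCC)[C@H](C=C)[C@H]1CCC=C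
F4 | step 5 | silyl ether ester: ethyl 8-(but-3-en-1-yl)-1-{[tert-butyl(dimethyl)silyl]oxymethyl}-3-oxabicyclo[5.1.0]oct-5-ene-5-carboxylate | CC(C)(C)[Si](C)(C)OC[C@@]12COCC(C(=O)OCC)=C[C@@H]1[C@H]2CCC=C
F5 | step 11 | open-chain chloro oxo ester: methyl 2-chloro-2-[1-(acetoxymethyl)-5-formyl-8-(3-oxobutyl)-3-oxabicyclo[5.1.0]octan-6-yl]acetate | CC(=O)OC[C@@]12COCC(C=O)[C@@H](C(Cl)C(=O)OC)[C@@H]1[C@H]2CCC(C)=O
F6 | step 12 | chlorine-free ortho ester: 18 with CH2 at C1 | CC(=O)OC[C@@]12COCC3=COC(OCC)(OCC)C[C@H]3[C@@H]1[C@H]2CCC(C)=O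
F7 | step 12 | cyclic ketene acetal: 2-ethoxy-4H-pyran fused through C4–C5 to the oxepane | CC(=O)OC[C@@]12COCC3=COC(OCC)=C[C@H]3[C@@H]1[C@H]2CCC(C)=O
F8 | step 12 | silyl ether lactone: 10-O-trimethylsilyl ether of 20 | CC(=O)OC[C@@]12COCC3=COC(=O)[C@@H]4[C@H]3[C@@H]1[C@H]2CC[C@]4(C)O[Si](C)(C)C
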